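**Retrosynthetic overview**
1. The target is cut back, through C20 acetate and benzyloxymethyl (BOM) ether removal, oxa-Michael closure of the spiro tetrahydrofuran at C13 and oxidation of a furan to the butenolide, to a 9α-hydroxy furan made from 2-(furan-3-yl)ethyllithium and a C9 ketone.
2. The C9 ketone with its 19,6β-lactone comes from a ring A/B diester with a C6 ketone: reduction to 6β-OH, lactonisation onto the syn ester, decarbomethoxylation and C4 methylation (the lactone fixes C4).
3. The strategy rests on this feature: C4 of ring A, the quaternary carbon carrying C18 and the lactone carbonyl C19, is bonded to the ring-fusion carbon C5, which sits next to the oxygen-bearing C6 of ring B. The C4–C5 bond is therefore made from a malonate carbon and the β-carbon of a C6 methyl enol ether by anodic malonyl radical cyclisation, which closes ring A.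
4. Ring B is an aromatic ring: asymmetric Birch reduction–alkylation of a 2,5-dimethoxy-3-methylbenzamide sets C10. The amide is reduced to the protected C20 CH2O group before the malonate is attached, because it could not be reduced selectively later beside two lactones.
5. Order of ring formation: ring B (from the arene), ring A (key step), 19,6-lactone, then spiro tetrahydrofuran and butyrolactone.

Key step: step 8

Remark: positions are numbered as in the labdanes (C1–C10 decalin, C11–C16 side chain, C17 on C8, C18 and C19 on C4, C20 on C10); β is the face of C20.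
Assumption: the Birch alkylation follows the chelated-enolate model of 2-methoxybenzamides of (S)-2-(methoxymethyl)pyrrolidine; were the sense opposite, the (R)-amine would be used and nothing else changes.

**Step 1**
Reactants: 1 3-methylsalicylic acid
Product: 3 2,5-dihydroxy-3-methylbenzoic acid, via aryl sulfate 2 (not isolated)
Conditions: K2S2O8, aq KOH, 0 °C to rt; then aq H2SO4, reflux
Reagents that add atoms: potassium peroxodisulfate, [K+].[K+].[O-]S(=O)(=O)OOS(=O)(=O)[O-]
Why: Elbs persulfate oxidation, in which the phenoxide attacks peroxodisulfate through its only free para position (C5) and the aryl sulfate is then hydrolysed by acid.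

**Step 2**
Reactants: 3 2,5-dihydroxy-3-methylbenzoic acid
Product: 5 2,5-dimethoxy-3-methylbenzoic acid, via methyl ester 4 (not isolated)
Conditions: Me2SO4, K2CO3, acetone, reflux; then aq NaOH, MeOH, reflux; HCl
Reagents that add atoms: dimethyl sulfate, COS(=O)(=O)OC; sodium hydroxide, [Na+].[OH-]
Why: Williamson-type O-methylation of both phenols and the carboxylate, then saponification of the only base-labile group.

**Step 3**
Reactants: 5 2,5-dimethoxy-3-methylbenzoic acid; 6 (S)-2-(methoxymethyl)pyrrolidine
Product: 8 (S)-1-(2,5-dimethoxy-3-methylbenzoyl)-2-(methoxymethyl)pyrrolidine, via acid chloride 7 (not isolated)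
Conditions: (COCl)2, DMF (cat.), CH2Cl2, 0 °C to rt; then 6, Et3N, CH2Cl2, 0 °C
Reagents that add atoms: none
Why: Acid chloride formation and N-acylation of the secondary amine, which leaves the stereocentre of the auxiliary untouched.

**Step 4**
Reactants: 8 (S)-1-(2,5-dimethoxy-3-methylbenzoyl)-2-(methoxymethyl)pyrrolidine; 9 1-chloro-3-iodopropane
Product: 11 (S)-2-(methoxymethyl)pyrrolidine amide of (1R)-1-(3-chloropropyl)-2,5-dimethoxy-3-methylcyclohexa-2,5-diene-1-carboxylic acid, via potassium amide enolate 10 (not isolated)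
Conditions: K, t-BuOH (1 equiv), NH3/THF, −78 °C; piperylene; then 9, −78 °C; NH4Cl
Reagents that add atoms: none
Why: Schultz asymmetric Birch reduction–alkylation, in which K+ is held between the enolate oxygen and the CH2OMe arm of the auxiliary, so the iodide end of 9 is attacked from the opposite face and the quaternary centre (later C10) is set.

**Step 5**
Reactants: 11 chloropropyl diene amide
Product: 12 [(1S)-1-(3-chloropropyl)-2,5-dimethoxy-3-methylcyclohexa-2,5-dien-1-yl]methanol
Conditions: LiH2NBH3 (from LiN(i-Pr)2 and H3N·BH3), THF, 0 °C to rt; aq NH4Cl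
Reagents that add atoms: none
Why: Reduction of an α-quaternary tertiary amide to the primary alcohol by lithium amidotrihydroborate, done here because no other reducible group is present yet; the auxiliary is released as the amine and the primary chloride is expected to survive at this temperature.

**Step 6**
Reactants: 12 neopentyl alcohol
Product: 13 (1S)-1-(benzyloxymethoxymethyl)-1-(3-chloropropyl)-2,5-dimethoxy-3-methylcyclohexa-2,5-diene
Conditions: BOMCl, i-Pr2NEt, CH2Cl2, 0 to 40 °C
Reagents that add atoms: benzyl chloromethyl ether, ClCOCc1ccccc1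
Why: Alkoxymethylation with an amine base avoids both a free alkoxide (which could close a tetrahydropyran onto the chloropropyl chain) and acid (which would hydrolyse the enol ethers).

**Step 7**
Reactants: 13 BOM ether chloride; 14 dimethyl malonate
Product: 16 dimethyl 2-{3-[(1S)-1-(benzyloxymethoxymethyl)-2,5-dimethoxy-3-methylcyclohexa-2,5-dien-1-yl]propyl}malonate, via primary iodide 15 (not isolated)
Conditions: NaI, acetone, reflux; then 14 (excess), NaH, THF/DMF, 60 °C
Reagents that add atoms: none
Why: Finkelstein exchange followed by malonic ester alkylation (SN2), with excess malonate to suppress dialkylation.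

**Step 8**
Reactants: 16 malonate-tethered bis(enol ether)
Product: 17 cis-fused ring A/B ketal: C4 geminal dimethyl ester, C6 dimethyl ketal, C8=C9 methyl enol ether, C10 CH2OBOM, H5 cis to C20
Conditions: Fe(C5H5)2 (ferrocene, 10 mol %), NaOMe (0.5 equiv), LiClO4, MeOH/THF, reticulated vitreous carbon anode, Pt cathode, undivided cell, constant current, rt
Reagents that add atoms: methanol, CO
Why: Methoxide (regenerated at the cathode) forms the malonate enolate, the anodically formed ferrocenium ion oxidises it to the electrophilic C4 malonyl radical, this adds to the unsubstituted β-carbon C5 of the C5=C6 enol ether, and the α-methoxy radical at C6 loses a second electron to an oxocarbenium ion that methanol traps as the dimethyl ketal. The closest known reactions are ferrocene-mediated anodic cyclisations of malonyl radicals onto alkenes and Mn(OAc)3-promoted oxidative cyclisations of malonates onto enol ethers. Ring A closes in the 6-exo-trig mode (C4–C5 bond, C6 exocyclic). The new stereocentre C5 is fixed by the three-carbon tether, which can deliver C4 only to the face of ring B that carries C1, so H5 ends cis to C20; this is corrected in step 9. The step needs attack at C5 and not at C9 or C6, which is secured by the polarity match and by the hindered tetrasubstituted C8=C9 enol ether, and it needs the enol ethers to stay unoxidised, which the low potential of the ferrocene couple secures.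

**Step 9**
Reactants: 17 cis-fused ketal
Product: 19 trans-fused C6 ketone (5α-H) with C4 diester and C8=C9 enol ether, via cis-fused C6 ketone 18 (not isolated)
Conditions: PPTS, acetone/H2O, 40 °C; then NaOMe (cat.), MeOH, 40 °C
Reagents that add atoms: water, O
Why: Mild acetal hydrolysis should cleave the dimethyl ketal before the hindered enol ether or the formaldehyde acetal, and methoxide then epimerises C5 through the enolate to the trans-decalin, which is favoured because only there is the quaternary C4 equatorial on ring B.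

**Step 10**
Reactants: 19 trans-fused C6 ketone
Product: 21 19,6β-lactone carrying the 4α-CO2Me group, via 6β-hydroxy diester 20 (not isolated)
Conditions: NaBH4, MeOH/THF, 0 °C to rt
Reagents that add atoms: none
Why: Borohydride reduction from the α-face (the β-face of C6 is screened by the axial C20 and C19 groups) gives the axial 6β-alkoxide, which lactonises by transesterification with the syn-axial 4β-ester and so tells the two esters on C4 apart.

**Step 11**
Reactants: 21 lactone ester
Product: 22 19,6β-lactone with 4α-H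
Conditions: LiCl, H2O, DMSO, 150 °C
Reagents that add atoms: none
Why: Krapcho dealkoxycarbonylation, in which chloride demethylates the ester and the lactone-stabilised carbanion is protonated; the bridging lactone leaves only the 4α position for hydrogen.

**Step 12**
Reactants: 22 lactone with 4α-H
Product: 24 4α-methyl-19,6β-lactone with C8=C9 methyl enol ether and C20 OBOM, via lithium lactone enolate 23 (not isolated)
Conditions: LiN(i-Pr)2, THF, −78 °C; MeI, −78 to 0 °C
Reagents that add atoms: iodomethane, CI
Why: Lactone enolate alkylation; C19 is held on the β-face by its bridge to O6, so iodomethane can enter C4 only from the α-face, which sets the quaternary centre with C18 α.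

**Step 13**
Reactants: 24 methylated lactone enol ether
Product: 25 20-(benzyloxymethoxy)-8α-methyl-9-oxo-19,6β-lactone (ketolactone)
Conditions: 1 M aq HCl, THF, rt to 40 °C
Reagents that add atoms: water, O
Why: Acid hydrolysis of the enol ether to the C9 ketone; C8 equilibrates through the enol to the equatorial 8α-methyl, because an 8β-methyl would be syn-axial to C20.

**Step 14**
Reactants: 26 2-(furan-3-yl)ethanol
Product: 27 3-(2-iodoethyl)furan
Conditions: I2, PPh3, imidazole, CH2Cl2, 0 °C to rt
Reagents that add atoms: iodine, II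
Why: Appel-type iodination of a primary alcohol under neutral conditions that the furan tolerates.

**Step 15**
Reactants: 25 ketolactone; 27 3-(2-iodoethyl)furan
Product: 29 20-(benzyloxymethoxy)-15,16-epoxy-9α-hydroxylabda-13(16),14-dien-19,6β-olide, via 2-(furan-3-yl)ethyllithium 28 (not isolated)
Conditions: 27, t-BuLi (2 equiv), Et2O, −78 °C; then 25, THF, −78 to 0 °C; aq NH4Cl
Reagents that add atoms: none
Why: Iodine–lithium exchange and 1,2-addition to the ketone from the equatorial β-direction, as with 2,2,6-trialkylcyclohexanones and 9-oxo-19,6β-olides of this series, because the α-face is closed by the axial hydrogens on C1, C5 and C7; this gives the axial 9α-hydroxyl and the β side chain.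

**Step 16**
Reactants: 29 9α-hydroxy furan
Product: 31 20-(benzyloxymethoxy)-9α,16-dihydroxylabd-13-ene-19,6β:15,16-diolide (C16 epimers), via furan endoperoxide 30 (not isolated)
Conditions: O2, visible light, rose bengal (cat.), i-Pr2NEt, CH2Cl2, −78 °C
Reagents that add atoms: dioxygen, O=O
Why: [4+2] addition of singlet oxygen to the furan and base-induced Kornblum–DeLaMare opening of the endoperoxide at the less hindered C15–H, which places the carbonyl on C15 and the hydroxyl on C16.

**Step 17**
Reactants: 31 γ-hydroxybutenolide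
Product: 32 20-(benzyloxymethoxy)-9α-hydroxylabd-13-ene-19,6β:15,16-diolide
Conditions: NaBH4, MeOH, 0 °C; then 1 M aq HCl
Reagents that add atoms: none
Why: Borohydride reduces the aldehyde of the ring-opened hydroxybutenolide, and the (Z)-hydroxy acid relactonises on acidification to the β-substituted butenolide.

**Step 18**
Reactants: 32 hydroxy butenolide
Product: 33 (13R)-20-(benzyloxymethoxy)-9α,13-epoxylabdane-19,6β:15,16-diolide
Conditions: DBU (cat.), toluene, rt
Reagents that add atoms: none
Why: Base-catalysed intramolecular oxa-Michael addition (5-exo-trig) of the tertiary 9α-alkoxide to C13; the flat C14–C15 half of the butenolide is expected to lie on the more crowded C10 side, which leads to 13R, and because the addition is reversible a 13S epimer can be separated and re-equilibrated.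

**Step 19**
Reactants: 33 spiro lactone BOM ether
Product: 34 (13R)-9α,13-epoxy-20-hydroxylabdane-19,6β:15,16-diolide
Conditions: H2, Pd(OH)2/C, EtOAc, rt
Reagents that add atoms: none
Why: Hydrogenolysis of the benzyloxymethyl ether (benzyl C–O cleavage, then loss of formaldehyde) at a stage where no C=C bond remains.

**Step 20**
Reactants: 34 C20 alcohol
Product: 35 (13R)-20-acetoxy-9α,13-epoxylabdane-19,6β:15,16-diolide (target)
Conditions: Ac2O, pyridine, DMAP (cat.), CH2Cl2, rt
Reagents that add atoms: acetic anhydride, CC(=O)OC(C)=O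
Why: DMAP-catalysed acetylation of the only hydroxyl group under conditions too mild to reopen the β-alkoxy lactone.

**Compound list**
1 | 3-methylsalicylic acid | Cc1cccc(C(=O)O)c1O | starting material
2 | 2-hydroxy-3-methyl-5-(sulfooxy)benzoic acid (present as its potassium salt, not isolated) | Cc1cc(OS(=O)(=O)O)cc(C(=O)O)c1O | intermediate
3 | 2,5-dihydroxy-3-methylbenzoic acid | Cc1cc(O)cc(C(=O)O)c1O | intermediate
4 | methyl 2,5-dimethoxy-3-methylbenzoate (not isolated) | COC(=O)c1cc(OC)cc(C)c1OC | intermediate
5 | 2,5-dimethoxy-3-methylbenzoic acid | COc1cc(C)c(OC)c(C(=O)O)c1 | intermediate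
6 | (S)-2-(methoxymethyl)pyrrolidine | COC[C@@H]1CCCN1 | starting material
7 | 2,5-dimethoxy-3-methylbenzoyl chloride (not isolated) | COc1cc(C)c(OC)c(C(=O)Cl)c1 | intermediate
8 | (S)-1-(2,5-dimethoxy-3-methylbenzoyl)-2-(methoxymethyl)pyrrolidine | COC[C@@H]1CCCN1C(=O)c1cc(OC)cc(C)c1OC | intermediate
9 | 1-chloro-3-iodopropane | ClCCCI | starting material
10 | potassium (2,5-dimethoxy-3-methylcyclohexa-2,5-dien-1-ylidene)[(2S)-2-(methoxymethyl)pyrrolidin-1-yl]methanolate (not isolated) | [K+].[O-]C(N1CCC[C@H]1COC)=C1C=C(OC)CC(C)=C1OC | intermediate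
11 | (S)-2-(methoxymethyl)pyrrolidine amide of (1R)-1-(3-chloropropyl)-2,5-dimethoxy-3-methylcyclohexa-2,5-diene-1-carboxylic acid | COC1=C[C@@](CCCCl)(C(=O)N2CCC[C@H]2COC)C(OC)=C(C)C1 | intermediate
12 | [(1S)-1-(3-chloropropyl)-2,5-dimethoxy-3-methylcyclohexa-2,5-dien-1-yl]methanol | COC1=C[C@@](CCCCl)(CO)C(OC)=C(C)C1 | intermediate
13 | (1S)-1-(benzyloxymethoxymethyl)-1-(3-chloropropyl)-2,5-dimethoxy-3-methylcyclohexa-2,5-diene | COC1=C[C@@](CCCCl)(COCOCc2ccccc2)C(OC)=C(C)C1 | intermediate
14 | dimethyl malonate | COC(=O)CC(=O)OC | starting material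
15 | (1S)-1-(benzyloxymethoxymethyl)-1-(3-iodopropyl)-2,5-dimethoxy-3-methylcyclohexa-2,5-diene (not isolated) | COC1=C[C@@](CCCI)(COCOCc2ccccc2)C(OC)=C(C)C1 | intermediate
16 | dimethyl 2-{3-[(1S)-1-(benzyloxymethoxymethyl)-2,5-dimethoxy-3-methylcyclohexa-2,5-dien-1-yl]propyl}malonate | COC1=C[C@@](CCCC(C(=O)OC)C(=O)OC)(COCOCc2ccccc2)C(OC)=C(C)C1 | intermediate
17 | cis-fused decalin: C4 geminal dimethyl ester, C6 dimethyl ketal, C8=C9 methyl enol ether, 10β-CH2OBOM, 5β-H | COC(=O)C1(C(=O)OC)CCC[C@]2(COCOCc3ccccc3)C(OC)=C(C)CC(OC)(OC)[C@H]12 | intermediate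
18 | cis-fused C6 ketone (5β-H), otherwise as 17 (not isolated) | COC(=O)C1(C(=O)OC)CCC[C@]2(COCOCc3ccccc3)C(OC)=C(C)CC(=O)[C@H]12 | intermediate
19 | trans-fused C6 ketone (5α-H): C4 geminal dimethyl ester, C8=C9 methyl enol ether, 10β-CH2OBOM | COC(=O)C1(C(=O)OC)CCC[C@]2(COCOCc3ccccc3)C(OC)=C(C)CC(=O)[C@@H]12 | intermediate
20 | 6β-hydroxy diester, otherwise as 19 (not isolated) | COC(=O)C1(C(=O)OC)CCC[C@]2(COCOCc3ccccc3)C(OC)=C(C)C[C@@H](O)[C@@H]12 | intermediate
21 | 19,6β-lactone with 4α-CO2Me, C8=C9 methyl enol ether, 10β-CH2OBOM, 5α-H | c1ccc(cc1)COCOC[C@@]12CCC[C@]3(C(=O)OC)C(=O)O[C@H](CC(C)=C1OC)[C@H]23 | intermediate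
22 | 19,6β-lactone with 4α-H, otherwise as 21 | c1ccc(cc1)COCOC[C@@]12CCC[C@@H]3C(=O)O[C@H](CC(C)=C1OC)[C@H]23 | intermediate
23 | lithium enolate of lactone 22, C4=C19–OLi (not isolated) | [Li+].[O-]C1=C2CCC[C@]3(COCOCc4ccccc4)C(OC)=C(C)C[C@@H](O1)[C@@H]23 | intermediate
24 | 4α-methyl-19,6β-lactone with C8=C9 methyl enol ether, 10β-CH2OBOM, 5α-H | c1ccc(cc1)COCOC[C@@]12CCC[C@]3(C)C(=O)O[C@H](CC(C)=C1OC)[C@H]23 | intermediate
25 | 20-(benzyloxymethoxy)-8α-methyl-9-oxo-19,6β-lactone (4α-methyl, 5α-H) | c1ccc(cc1)COCOC[C@@]12CCC[C@]3(C)C(=O)O[C@H](C[C@@H](C)C1=O)[C@H]23 | intermediate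
26 | 2-(furan-3-yl)ethanol | OCCc1ccoc1 | starting material
27 | 3-(2-iodoethyl)furan | ICCc1ccoc1 | intermediate
28 | 2-(furan-3-yl)ethyllithium (not isolated) | [Li]CCc1ccoc1 | intermediate
29 | 20-(benzyloxymethoxy)-15,16-epoxy-9α-hydroxylabda-13(16),14-dien-19,6β-olide | c1ccc(cc1)COCOC[C@@]12CCC[C@]3(C)C(=O)O[C@H](C[C@@H](C)[C@]1(O)CCc1ccoc1)[C@H]23 | intermediate
30 | 15,16-endoperoxide of furan 29 (2,3,7-trioxabicyclo[2.2.1]hept-5-ene, not isolated) | c1ccc(cc1)COCOC[C@@]12CCC[C@]3(C)C(=O)O[C@H](C[C@@H](C)[C@]1(O)CCC1=CC4OOC1O4)[C@H]23 | intermediate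
31 | 20-(benzyloxymethoxy)-9α,16-dihydroxylabd-13-ene-19,6β:15,16-diolide (C16 epimers) | c1ccc(cc1)COCOC[C@@]12CCC[C@]3(C)C(=O)O[C@H](C[C@@H](C)[C@]1(O)CCC1=CC(=O)OC1O)[C@H]23 | intermediate
32 | 20-(benzyloxymethoxy)-9α-hydroxylabd-13-ene-19,6β:15,16-diolide | c1ccc(cc1)COCOC[C@@]12CCC[C@]3(C)C(=O)O[C@H](C[C@@H](C)[C@]1(O)CCC1=CC(=O)OC1)[C@H]23 | intermediate
33 | (13R)-20-(benzyloxymethoxy)-9α,13-epoxylabdane-19,6β:15,16-diolide | c1ccc(cc1)COCOC[C@@]12CCC[C@]3(C)C(=O)O[C@H](C[C@@H](C)[C@]14CC[C@@]1(COC(=O)C1)O4)[C@H]23 | intermediate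
34 | (13R)-9α,13-epoxy-20-hydroxylabdane-19,6β:15,16-diolide | OC[C@@]12CCC[C@]3(C)C(=O)O[C@H](C[C@@H](C)[C@]14CC[C@@]1(COC(=O)C1)O4)[C@H]23 | intermediate
35 | (13R)-20-acetoxy-9α,13-epoxylabdane-19,6β:15,16-diolide (8α-methyl, 5α-H) | CC(=O)OC[C@@]12CCC[C@]3(C)C(=O)O[C@H](C[C@@H](C)[C@]14CC[C@@]1(COC(=O)C1)O4)[C@H]23 | target

**Step count**
Total: 20 steps. Longest linear sequence: 19 steps (steps 1–13 and 15–20; step 14 makes the side-chain iodide).

**Steps most likely to fail**

Step 8. The malonyl radical may be quenched before it cyclises, or the enol ethers may be oxidised or solvolysed near the anode. The fallback sets out from 16. DBU and CBrCl3 in CH2Cl2 at 0 °C should brominate the malonate carbon and give dimethyl 2-bromo-2-{3-[(1S)-1-(benzyloxymethoxymethyl)-2,5-dimethoxy-3-methylcyclohexa-2,5-dien-1-yl]propyl}malonate F1. Blue-light irradiation with Ru(bpy)3Cl2 (1 mol %) and 2,6-lutidine in MeOH should then cleave the C–Br bond reductively. The same 6-exo closure follows, the oxidised photocatalyst takes the electron from the C6 radical, and methanol gives ketal 17, where the route is rejoined. This is the known photoredox oxyalkylation of enol ethers and enamides with bromomalonates.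

Step 18. Facial selectivity at C13 may be poor, because the CH2O and CH2C=O arms of the butenolide differ little in size, and the addition may reverse. The fallback makes C13 non-stereogenic until a catalyst-controlled last step, and sets out from 25.
- (4-Iodobut-1-yn-1-yl)trimethylsilane and t-BuLi give [4-(trimethylsilyl)but-3-yn-1-yl]lithium F5, which should add to the C9 ketone as in step 15 to give the 9α-hydroxy silylalkyne F6.
- K2CO3 in MeOH should remove the silyl group to give the terminal alkynol F7.
- (Ph3P)AuCl with AgOTf (cat.) should close the ring by 5-exo-dig hydroalkoxylation to the spiro 2-methylenetetrahydrofuran F8.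
- Dichloroketene (Cl3CCOCl, zinc–copper couple, Et2O/DME) should add [2+2] to this enol ether, with the carbonyl carbon on the CH2 terminus, to give the dichlorocyclobutanone F9.
- Zn in AcOH should dechlorinate it to the spiro cyclobutanone F10, whose two CH2 arms at C13 are identical.
- A desymmetrising Baeyer–Villiger oxidation (a chiral phosphoric acid with aqueous H2O2, or a Baeyer–Villiger monooxygenase) then chooses which CH2 migrates and should give 33, where the route is rejoined.

Step 15. The organolithium may enolise the hindered ketone toward C8 instead of adding, or may add from the α-face. The fallback sets out from 25. Methylenation with the Lombardo–Takai reagent (Zn, CH2Br2, TiCl4) should give the 9(11)-exocyclic alkene F2. mCPBA with NaHCO3 should epoxidise it anti to the axial C20 group to give the 9α,11-epoxide F3. (Furan-3-ylmethyl)magnesium chloride F4, made from 3-(chloromethyl)furan and Mg, with CuI (cat.) should open the epoxide at the primary C11 and give 29, where the route is rejoined.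

**Further compounds**
F1 | step 8 | dimethyl 2-bromo-2-{3-[(1S)-1-(benzyloxymethoxymethyl)-2,5-dimethoxy-3-methylcyclohexa-2,5-dien-1-yl]propyl}malonate | COC1=C[C@@](CCCC(Br)(C(=O)OC)C(=O)OC)(COCOCc2ccccc2)C(OC)=C(C)C1
F2 | step 15 | 20-(benzyloxymethoxy)-9-methylene analogue of 25 (9(11)-exocyclic alkene) | c1ccc(cc1)COCOC[C@@]12CCC[C@]3(C)C(=O)O[C@H](C[C@@H](C)C1=C)[C@H]23
F3 | step 15 | 20-(benzyloxymethoxy)-9α,11-epoxide of F2 | c1ccc(cc1)COCOC[C@@]12CCC[C@]3(C)C(=O)O[C@H](C[C@@H](C)[C@]14CO4)[C@H]23
F4 | step 15 | (furan-3-ylmethyl)magnesium chloride | Cl[Mg]Cc1ccoc1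
F5 | step 18 | [4-(trimethylsilyl)but-3-yn-1-yl]lithium | [Li]CCC#C[Si](C)(C)C
F6 | step 18 | 9α-hydroxy-9β-[4-(trimethylsilyl)but-3-yn-1-yl] adduct of 25 | c1ccc(cc1)COCOC[C@@]12CCC[C@]3(C)C(=O)O[C@H](C[C@@H](C)[C@]1(O)CCC#C[Si](C)(C)C)[C@H]23
F7 | step 18 | 9α-hydroxy-9β-(but-3-yn-1-yl) lactone | c1ccc(cc1)COCOC[C@@]12CCC[C@]3(C)C(=O)O[C@H](C[C@@H](C)[C@]1(O)CCC#C)[C@H]23
F8 | step 18 | spiro 2-methylenetetrahydrofuran (9α,13-epoxy, C13=CH2) | c1ccc(cc1)COCOC[C@@]12CCC[C@]3(C)C(=O)O[C@H](C[C@@H](C)[C@]14CCC(=C)O4)[C@H]23
F9 | step 18 | spiro 2,2-dichlorocyclobutanone on C13 (C13 epimers) | c1ccc(cc1)COCOC[C@@]12CCC[C@]3(C)C(=O)O[C@H](C[C@@H](C)[C@]14CCC5(CC(=O)C5(Cl)Cl)O4)[C@H]23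
F10 | step 18 | spiro cyclobutanone on C13 | c1ccc(cc1)COCOC[C@@]12CCC[C@]3(C)C(=O)O[C@H](C[C@@H](C)[C@]14CCC5(CC(=O)C5)O4)[C@H]23
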